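**Plan**
- Retrosynthesis: the four O–alkyl bonds are cut last. Flavone ring C is cut at O1–C2 (cyclodehydration), C2–C3 (Baker–Venkataraman acyl shift) and C4–C4a (ortho-acetylation), which leaves a 2-aryl-3,5-diethoxyphenol.
- Ring A is then cut at C8–C8a, C6–C7 and C4a–C8a into 3-ethoxycyclobut-2-en-1-one and a coumarin-6-yl ethoxyalkyne. The aryl–alkyne bond leads back to 6-bromo-7-methoxycoumarin, and the coumarin lactone to 4-bromoresorcinol and malic acid.
- Forward order of rings: coumarin pyranone (Pechmann), then flavone ring A by benzannulation on the alkyne already attached to coumarin C6, then ring C; ring B arrives as 4-methoxybenzoyl chloride.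
- Enabling feature: flavone ring A (C4a, C5, C6, C7, C8, C8a) is a phloroglucinol ring. The benzannulation delivers it with ethers on the C5 and C7 oxygens and the only free hydroxyl on C8a, next to the coumarin-bearing C8, so ring C can close in one direction only.
- Stereochemistry: the target has no stereocentre; the one sp3 carbon that appears during the cascade is lost on aromatisation.

Key step: step 4

Assumption: the biaryl axis of the target is drawn without configuration, so no axial control is planned, and 3-ethoxycyclobut-2-en-1-one is taken as a catalogue reagent.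

Step 1
Reactants: 1 4-bromoresorcinol (4-bromobenzene-1,3-diol); 2 DL-malic acid
Product: 4 6-bromo-7-hydroxy-2H-chromen-2-one, via 3-oxopropanoic acid 3 (not isolated)
Conditions: conc. H2SO4, 110 °C; ice–water
Reagents that add atoms: none
Why: Von Pechmann condensation, in which malic acid loses CO and water in hot sulfuric acid to give formylacetic acid 3, which attacks the carbon para to one hydroxyl and ortho to the other and lactonises, so that bromine ends at C6 and the free hydroxyl at C7.

Step 2
Reactants: 4 6-bromo-7-hydroxy-2H-chromen-2-one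
Product: 5 6-bromo-7-methoxy-2H-chromen-2-one
Conditions: MeI, K2CO3, acetone, 56 °C
Reagents that add atoms: iodomethane, CI
Why: Williamson etherification of the acidic 7-hydroxyl under carbonate conditions that leave the lactone closed; the methyl ether keeps this phenol away from the organometallic and ketene intermediates of the next two steps.

Step 3
Reactants: 5 6-bromo-7-methoxy-2H-chromen-2-one; 6 ethoxyethyne
Product: 9 6-(ethoxyethynyl)-7-methoxy-2H-chromen-2-one, via lithium ethoxyacetylide 7 (not isolated), via ethoxyethynylzinc chloride 8 (not isolated)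
Conditions: 6, n-BuLi, THF, −78 °C; ZnCl2, −78 to 0 °C; then 5, Pd(PPh3)4 (5 mol %), THF, 50 °C; chromatography on Et3N-deactivated silica
Reagents that add atoms: none
Why: Negishi alkynylation, in which the zinc acetylide is mild enough to tolerate the lactone and zerovalent palladium inserts into the C6–Br bond, so that the later hindered biaryl bond is made here as an unhindered sp2–sp bond.

Step 4
Reactants: 9 6-(ethoxyethynyl)-7-methoxy-2H-chromen-2-one; 10 3-ethoxycyclobut-2-en-1-one
Product: 15 6-(2,4-diethoxy-6-hydroxyphenyl)-7-methoxy-2H-chromen-2-one, via vinylketene 11 (not isolated), via vinylcyclobutenone 12 (not isolated), via dienylketene 13 (not isolated), via cyclohexadienone 14 (not isolated)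
Conditions: 10 (1.3 equiv), degassed toluene, 80–90 °C, sealed tube
Reagents that add atoms: none
Why: This is a Danheiser benzannulation of a cyclobutenone with an alkoxyalkyne: thermal four-electron conrotatory opening of 10 gives vinylketene 11, which adds (2+2) across the triple bond of 9 to give cyclobutenone 12 (flavone C8–C8a and C6–C7), and 12 opens reversibly to dienylketene 13. Ring A closes by a thermal six-electron disrotatory electrocyclization of 13 that joins the ketene carbon to the terminal methylene (C4a–C8a) to give dienone 14, and enolisation of 14 to phenol 15 makes the cascade irreversible. No stereocentre results, because the sp3 carbon of 12 is racemic and is erased on ring opening. The step needs one regiochemical outcome of the ketene–alkyne addition, and the ethoxy group secures it by polarising the triple bond so that the aryl-bearing carbon is the nucleophile that attacks the central ketene carbon; this puts the coumarin on C8, between the free hydroxyl on C8a (the former ketene carbonyl) and the C7 ethoxy group. The temperature is kept at or below about 90 °C because ethyl ynol ethers lose ethylene by a retro-ene reaction when heated harder, and the methyl ether on the coumarin leaves no second phenol to trap the ketene.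

Step 5
Reactants: 15 6-(2,4-diethoxy-6-hydroxyphenyl)-7-methoxy-2H-chromen-2-one
Product: 17 6-(3-acetyl-4,6-diethoxy-2-hydroxyphenyl)-7-methoxy-2H-chromen-2-one, via difluoroboron chelate 16 (not isolated)
Conditions: Ac2O, BF3·OEt2, 80 °C; then EtOH–H2O, 80 °C
Reagents that add atoms: acetic anhydride, CC(=O)OC(C)=O
Why: Friedel–Crafts/Fries ortho-acylation of a phloroglucinol dialkyl ether, in which the one free carbon ortho to the hydroxyl (C4a) is the only site where the ketone is held as a six-membered difluoroboron chelate, which favours it over the carbon between the two ethoxy groups, while the deactivated coumarin ring does not compete.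

Step 6
Reactants: 17 6-(3-acetyl-4,6-diethoxy-2-hydroxyphenyl)-7-methoxy-2H-chromen-2-one; 18 4-methoxybenzoyl chloride
Product: 19 2-acetyl-3,5-diethoxy-6-(7-methoxy-2-oxo-2H-chromen-6-yl)phenyl 4-methoxybenzoate
Conditions: pyridine, DMAP (cat.), CH2Cl2, 40 °C
Reagents that add atoms: none
Why: DMAP-catalysed O-acylation of the hindered, hydrogen-bonded phenol with an acid chloride, which places the ring B carbonyl on the C8a oxygen for the acyl shift.

Step 7
Reactants: 19 2-acetyl-3,5-diethoxy-6-(7-methoxy-2-oxo-2H-chromen-6-yl)phenyl 4-methoxybenzoate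
Product: 20 1-[4,6-diethoxy-2-hydroxy-3-(7-methoxy-2-oxo-2H-chromen-6-yl)phenyl]-3-(4-methoxyphenyl)propane-1,3-dione
Conditions: LiN(SiMe3)2 (3 equiv), THF, −78 to 0 °C; aq. HCl
Reagents that add atoms: none
Why: Baker–Venkataraman rearrangement, in which the lithium enolate of the acetyl group attacks the neighbouring aryl ester through a six-membered transition state (forming C2–C3), and the hindered amide base at low temperature spares the coumarin lactone.

Step 8
Reactants: 20 1-[4,6-diethoxy-2-hydroxy-3-(7-methoxy-2-oxo-2H-chromen-6-yl)phenyl]-3-(4-methoxyphenyl)propane-1,3-dione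
Product: 21 5,7-diethoxy-8-(7-methoxy-2-oxo-2H-chromen-6-yl)-2-(4-methoxyphenyl)-4H-chromen-4-one
Conditions: H2SO4 (cat.), AcOH, 95 °C
Reagents that add atoms: none
Why: Acid-catalysed cyclodehydration of a 2-hydroxyaryl 1,3-diketone, in which the only free phenol (on C8a) adds 6-exo-trig to the aroyl carbonyl and loss of water gives the 4-pyranone, so the coumarin can only end on C8.

Step 9
Reactants: 21 5,7-diethoxy-8-(7-methoxy-2-oxo-2H-chromen-6-yl)-2-(4-methoxyphenyl)-4H-chromen-4-one
Product: 22 5,7-dihydroxy-8-(7-hydroxy-2-oxo-2H-chromen-6-yl)-2-(4-hydroxyphenyl)-4H-chromen-4-one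
Conditions: BBr3 (12 equiv), CH2Cl2, −78 to 40 °C; MeOH, then H2O
Reagents that add atoms: none
Why: Lewis-acid ether cleavage, in which BBr3 binds each aryl ether oxygen and bromide removes the alkyl group by SN2, cleaving both methyl and both ethyl ethers (the C5 ether fastest, helped by the C4 carbonyl) while the lactone and the pyranone survive.

**Compound list**
1 | 4-bromoresorcinol (4-bromobenzene-1,3-diol) | Oc1ccc(Br)c(O)c1 | starting material
2 | DL-malic acid (2-hydroxybutanedioic acid) | OC(CC(O)=O)C(O)=O | starting material
3 | 3-oxopropanoic acid (formylacetic acid), formed in situ | O=CCC(O)=O | intermediate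
4 | 6-bromo-7-hydroxy-2H-chromen-2-one | O=c1ccc2cc(Br)c(O)cc2o1 | intermediate
5 | 6-bromo-7-methoxy-2H-chromen-2-one | COc1cc2oc(=O)ccc2cc1Br | intermediate
6 | ethoxyethyne | CCOC#C | starting material
7 | lithium ethoxyacetylide, formed in situ | [Li]C#COCC | intermediate
8 | ethoxyethynylzinc chloride, formed in situ | CCOC#C[Zn]Cl | intermediate
9 | 6-(ethoxyethynyl)-7-methoxy-2H-chromen-2-one | CCOC#Cc1cc2ccc(=O)oc2cc1OC | intermediate
10 | 3-ethoxycyclobut-2-en-1-one | CCOC1=CC(=O)C1 | starting material
11 | 3-ethoxybuta-1,3-dien-1-one (vinylketene), formed in situ | C=C(OCC)C=C=O | intermediate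
12 | 3-ethoxy-4-(1-ethoxyethenyl)-2-(7-methoxy-2-oxo-2H-chromen-6-yl)cyclobut-2-en-1-one (racemic), formed in situ | CCOC(=C)C1C(=O)C(c2cc3ccc(=O)oc3cc2OC)=C1OCC | intermediate
13 | (3E)-3,5-diethoxy-2-(7-methoxy-2-oxo-2H-chromen-6-yl)hexa-1,3,5-trien-1-one (dienylketene, ketene and ethoxyvinyl groups cis), formed in situ | O=C=C(c1cc2ccc(=O)oc2cc1OC)/C(OCC)=C\C(OCC)=C | intermediate
14 | 3,5-diethoxy-2-(7-methoxy-2-oxo-2H-chromen-6-yl)cyclohexa-2,4-dien-1-one, formed in situ | CCOC1=CC(OCC)=C(C(=O)C1)c1cc2ccc(=O)oc2cc1OC | intermediate
15 | 6-(2,4-diethoxy-6-hydroxyphenyl)-7-methoxy-2H-chromen-2-one | CCOc1cc(O)c(c(OCC)c1)-c1cc2ccc(=O)oc2cc1OC | intermediate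
16 | O,O-difluoroboron chelate of ketone 17 (boron bridging the phenolic and acetyl oxygens), formed in situ | CC1=[O+][B-](F)(F)Oc2c1c(OCC)cc(OCC)c2-c1cc2ccc(=O)oc2cc1OC | intermediate
17 | 6-(3-acetyl-4,6-diethoxy-2-hydroxyphenyl)-7-methoxy-2H-chromen-2-one | CC(=O)c1c(OCC)cc(OCC)c(c1O)-c1cc2ccc(=O)oc2cc1OC | intermediate
18 | 4-methoxybenzoyl chloride | COc1ccc(cc1)C(Cl)=O | starting material
19 | 2-acetyl-3,5-diethoxy-6-(7-methoxy-2-oxo-2H-chromen-6-yl)phenyl 4-methoxybenzoate | CC(=O)c1c(OCC)cc(OCC)c(c1OC(=O)c1ccc(OC)cc1)-c1cc2ccc(=O)oc2cc1OC | intermediate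
20 | 1-[4,6-diethoxy-2-hydroxy-3-(7-methoxy-2-oxo-2H-chromen-6-yl)phenyl]-3-(4-methoxyphenyl)propane-1,3-dione | COc1ccc(cc1)C(=O)CC(=O)c1c(OCC)cc(OCC)c(c1O)-c1cc2ccc(=O)oc2cc1OC | intermediate
21 | 5,7-diethoxy-8-(7-methoxy-2-oxo-2H-chromen-6-yl)-2-(4-methoxyphenyl)-4H-chromen-4-one | CCOc1cc(OCC)c(-c2cc3ccc(=O)oc3cc2OC)c2oc(cc(=O)c12)-c1ccc(OC)cc1 | intermediate
22 | 5,7-dihydroxy-8-(7-hydroxy-2-oxo-2H-chromen-6-yl)-2-(4-hydroxyphenyl)-4H-chromen-4-one | O=c1ccc2cc(-c3c(O)cc(O)c4c(=O)cc(-c5ccc(O)cc5)oc34)c(O)cc2o1 | target

**Step count and risks**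
Total steps: 9. Longest linear sequence: 9 steps (1 to 22).

Most likely to fail, step 4: the donor-substituted cyclobutenone 10 may open only above about 90 °C, and at that temperature retro-ene loss of ethylene from the ynol ether and dimerisation of the vinylketene can outrun the (2+2) capture. The fallback sets out from 9 and returns at 15, and makes the same vinylketene at room temperature by known 1,4-dehydrochlorination. Commercial ethyl (E)-3-ethoxybut-2-enoate is saponified with KOH to potassium (E)-3-ethoxybut-2-enoate F1, and oxalyl chloride converts this into (E)-3-ethoxybut-2-enoyl chloride F2. Slow addition of F2 to 9 and Et3N in CH2Cl2 at 0–25 °C generates vinylketene 11, which is trapped by 9 in the known ketene–ynol ether (2+2) addition to give cyclobutenone 12. Once the ynol ether is consumed, warming in toluene to 80 °C takes 12 through 13 and 14 to 15.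

Second, step 3: slow oxidative addition into the electron-rich, ortho-methoxy aryl bromide may let the zinc acetylide homocouple, and traces of acid may hydrate the ynol ether during isolation. The fallback sets out from 5 and returns at 9 under neutral conditions. Copper-catalysed halogen exchange (CuI, NaI, trans-N,N'-dimethylcyclohexane-1,2-diamine, dioxane, 110 °C) gives 6-iodo-7-methoxy-2H-chromen-2-one F3. Quenching lithium acetylide 7 with Bu3SnCl gives the distillable tributyl(ethoxyethynyl)stannane F4. Stille coupling of F3 with F4 (Pd(PPh3)4, toluene, 50 °C) then delivers 9 without any organolithium or zinc halide in the flask.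

Third, step 5: acylation may occur at the ring carbon between the two ethoxy groups, or the Lewis acid may cleave an ethyl ether. The fallback sets out from 15 and returns at 17 by a boron-tethered Hoesch acylation (Sugasawa type). BCl3 converts the phenol into a dichloroboron phenoxide that delivers acetonitrile only to the free ortho carbon (BCl3, MeCN, 1,2-dichloroethane, 0–25 °C), giving the ketimine 6-[4,6-diethoxy-2-hydroxy-3-(1-iminoethyl)phenyl]-7-methoxy-2H-chromen-2-one F5. Warm aqueous HCl hydrolyses F5 to 17.

**Further compounds**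
F1 | step 4 | potassium (E)-3-ethoxybut-2-enoate | CCO/C(C)=C/C(=O)[O-].[K+]
F2 | step 4 | (E)-3-ethoxybut-2-enoyl chloride | CCO/C(C)=C/C(Cl)=O
F3 | step 3 | 6-iodo-7-methoxy-2H-chromen-2-one | COc1cc2oc(=O)ccc2cc1I
F4 | step 3 | tributyl(ethoxyethynyl)stannane | CCCC[Sn](CCCC)(CCCC)C#COCC
F5 | step 5 | 6-[4,6-diethoxy-2-hydroxy-3-(1-iminoethyl)phenyl]-7-methoxy-2H-chromen-2-one | CC(=N)c1c(OCC)cc(OCC)c(c1O)-c1cc2ccc(=O)oc2cc1OC
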